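**Strategy.** The route rests on a [4+2] disconnection of ring B of the cis-fused decalin. Cutting C8–C8a and C5–C4a leaves the tetrasubstituted C=C of a 4-oxocyclohex-2-ene-1-carboxylate (ring A, already carrying the C1 ester and the C2 methyl) and (E)-8-methylnona-1,3,7-triene, which supplies C5–C8 and the homoprenyl chain. One Lewis-acid-promoted Diels–Alder reaction forms both bonds, the two vicinal methyl-bearing quaternary carbons C4a/C8a and the cis ring fusion. A methyl stereocentre installed by organocatalysis steers the facial course and is then corrected by dehydrogenation/reduction. Olefin migration to C5=C6, Wolff–Kishner deoxygenation and epoxide opening by the acid complete the glyceride.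

Key step: step 3

Remark: locants are those of the octahydronaphthalene skeleton of the target acid (C1 carboxyl-bearing, C2 secondary methyl, C4a/C8a ring fusion, C5 side chain; ring A = C1–C4, ring B = C5–C8); 5-methylhex-4-enal is taken as a catalogue aldehyde, otherwise one Claisen rearrangement away from 2-methylbut-3-en-2-ol.

Step 1
Reactants: 1 methyl acetoacetate; 2 (E)-hex-4-en-3-one
Product: 5 methyl (1S,6S)-2,3,6-trimethyl-4-oxocyclohex-2-ene-1-carboxylate, via Michael adduct 3 (not isolated), via aldol 4 (not isolated)
Conditions: 9-amino-9-deoxy-epi-quinidine (20 mol %), CF3CO2H (40 mol %), toluene, 25 °C; then TsOH·H2O (10 mol %), toluene, 110 °C, azeotropic removal of water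
Reagents that add atoms: none
Why: Iminium-catalysed enantioselective Michael addition of the β-keto ester to the enone sets C6 (the cinchona primary amine shields one face of the iminium ion; the quinine-derived pseudo-enantiomer is used if the sense proves opposite), and acid-mediated aldol condensation of the ethyl ketone onto the acetyl group (Robinson-type annulation) closes the ring; C1 stays epimerisable, so the cis ester 5 is drawn from the equilibrium mixture and the trans epimer is re-equilibrated with base.

Step 2
Reactants: 6 5-methylhex-4-enal; 7 diethyl allylphosphonate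
Product: 8 (3E)-8-methylnona-1,3,7-triene
Conditions: 7, n-BuLi, THF/HMPA, −78 °C; then 6, −78 → 25 °C
Reagents that add atoms: none
Why: Horner–Wadsworth–Emmons olefination of the aldehyde with the α-lithiated allylphosphonate should give the E-configured 1,3-diene; no stereocentre is formed and any Z isomer cannot reach the s-cis form needed in step 3.

Step 3
Reactants: 5 methyl (1S,6S)-2,3,6-trimethyl-4-oxocyclohex-2-ene-1-carboxylate; 8 (3E)-8-methylnona-1,3,7-triene
Product: 9 methyl (1S,2S,4aR,8aR)-2,4a,8a-trimethyl-5-(4-methylpent-3-en-1-yl)-4-oxo-1,2,3,4,4a,5,8,8a-octahydronaphthalene-1-carboxylate (C5 epimers)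
Conditions: AlBr3/AlMe3 (5:1, 0.5 equiv), 8 (3 equiv), toluene/CH2Cl2, −10 → 25 °C
Reagents that add atoms: none
Why: Lewis-acid-activated, asynchronous but suprafacial [4+2] cycloaddition in which the aluminium-complexed enone C=C of 5 (its C2 and C3, the later C8a and C4a) takes up the s-cis diene, the unsubstituted diene terminus bonding to the β-carbon C8a and the alkyl-bearing terminus to the α-carbon C4a ("ortho" orientation). The closest known reaction type is the AlBr3/AlMe3-promoted Diels–Alder addition of dienes to β,β-disubstituted and tetrasubstituted cyclohexenones, which builds vicinal quaternary carbons, together with the anti-selective diene additions to 5-substituted cyclohexenones such as carvone. Ring B is closed as a six-membered ring in an intermolecular [4+2] mode, both σ bonds forming on one face of the alkene, which fixes the cis fusion and the cis relation of the angular methyls at C4a and C8a. Their absolute configuration should follow from attack on the cis ester in the half-chair with the C1 ester pseudoaxial (relief of allylic strain against the neighbouring vinylic methyl) and the C2 methyl equatorial, on the face anti to both groups; C5 forms as an endo/exo mixture of no consequence because it becomes sp2 in step 6. The step needs regioselectivity (matched polarisation of the 1-alkyl diene and the complexed enone), facial selectivity (the two ring A substituents) and survival of the trisubstituted chain olefin (AlMe3 as proton scavenger, low temperature). The C2 methyl therefore emerges on the face opposite to that of the target and is corrected in steps 4 and 5.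

Step 4
Reactants: 9 methyl (1S,2S,4aR,8aR)-2,4a,8a-trimethyl-5-(4-methylpent-3-en-1-yl)-4-oxo-1,2,3,4,4a,5,8,8a-octahydronaphthalene-1-carboxylate
Product: 10 methyl (1S,4aR,8aR)-2,4a,8a-trimethyl-5-(4-methylpent-3-en-1-yl)-4-oxo-1,4,4a,5,8,8a-hexahydronaphthalene-1-carboxylate
Conditions: IBX (2.5 equiv), 4-methoxypyridine N-oxide (2.5 equiv), DMSO, 25 °C
Reagents that add atoms: none
Why: IBX-mediated α,β-dehydrogenation of the ketone through its enol; C3 is the only α-carbon with hydrogens (C4a is quaternary), so the single enone C2=C3 should form, erasing the mis-set C2 centre while C1, C4a and C8a are untouched under the neutral conditions.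

Step 5
Reactants: 10 methyl (1S,4aR,8aR)-2,4a,8a-trimethyl-5-(4-methylpent-3-en-1-yl)-4-oxo-1,4,4a,5,8,8a-hexahydronaphthalene-1-carboxylate
Product: 12 methyl (1S,2R,4aR,8aR)-2,4a,8a-trimethyl-5-(4-methylpent-3-en-1-yl)-4-oxo-1,2,3,4,4a,5,8,8a-octahydronaphthalene-1-carboxylate, via lithium enolate 11 (not isolated)
Conditions: Li (2.2 equiv), NH3(l)/THF, t-BuOH (1 equiv), −78 °C; then NH4Cl
Reagents that add atoms: none
Why: Dissolving-metal (Birch-type) conjugate reduction of the enone; the β-carbon C2 is protonated axially in the half-chair that keeps the C1 ester equatorial (the other half-chair would force the ester into a 1,3-diaxial clash with the C4a methyl), which should place the C2 methyl equatorial, trans to the ester and on the ring B face as in the target, while the ester and the isolated olefins are not reduced at −78 °C with a limited amount of lithium.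

Step 6
Reactants: 12 methyl (1S,2R,4aR,8aR)-2,4a,8a-trimethyl-5-(4-methylpent-3-en-1-yl)-4-oxo-1,2,3,4,4a,5,8,8a-octahydronaphthalene-1-carboxylate
Product: 13 methyl (1S,2R,4aR,8aR)-2,4a,8a-trimethyl-5-(4-methylpent-3-en-1-yl)-4-oxo-1,2,3,4,4a,7,8,8a-octahydronaphthalene-1-carboxylate
Conditions: RuHCl(CO)(PPh3)3 (5 mol %), toluene, 110 °C
Reagents that add atoms: none
Why: Ruthenium-hydride-catalysed olefin isomerisation (hydrometalation/β-hydride elimination) should move the cis-disubstituted C6=C7 bond to the thermodynamically favoured trisubstituted C5=C6 position, the only more substituted position within reach because C4a and C8a are quaternary; both C5 epimers converge on one product, no stereocentre is formed, and the hindered trisubstituted olefins are poor substrates for further migration.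

Step 7
Reactants: 13 methyl (1S,2R,4aR,8aR)-2,4a,8a-trimethyl-5-(4-methylpent-3-en-1-yl)-4-oxo-1,2,3,4,4a,7,8,8a-octahydronaphthalene-1-carboxylate
Product: 15 (1S,2R,4aR,8aR)-2,4a,8a-trimethyl-5-(4-methylpent-3-en-1-yl)-1,2,3,4,4a,7,8,8a-octahydronaphthalene-1-carboxylic acid, via hydrazone 14 (not isolated)
Conditions: N2H4·H2O, diethylene glycol, 130 °C; then KOH, 200 °C; then aq. HCl
Reagents that add atoms: potassium hydroxide [K+].[OH-]
Why: Wolff–Kishner reduction of the hindered C4 ketone via its hydrazone with concurrent saponification of the methyl ester; the base equilibrates C1 to the equatorial carboxylate trans to the C2 methyl, which is the configuration of the target, and isolated olefins are inert to the conditions.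

Step 8
Reactants: 16 (S)-glycidol
Product: 17 (R)-glycidyl acetate
Conditions: Ac2O, Et3N, DMAP (cat.), CH2Cl2, 0 °C
Reagents that add atoms: acetic anhydride CC(=O)OC(C)=O
Why: DMAP-catalysed O-acetylation of the primary alcohol; the stereocentre is not touched (the descriptor changes from S to R only through the priority rules).

Step 9
Reactants: 15 (1S,2R,4aR,8aR)-2,4a,8a-trimethyl-5-(4-methylpent-3-en-1-yl)-1,2,3,4,4a,7,8,8a-octahydronaphthalene-1-carboxylic acid; 17 (R)-glycidyl acetate
Product: 18 (2S)-3-(acetyloxy)-2-hydroxypropyl (1S,2R,4aR,8aR)-2,4a,8a-trimethyl-5-(4-methylpent-3-en-1-yl)-1,2,3,4,4a,7,8,8a-octahydronaphthalene-1-carboxylate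
Conditions: 17 (1.3 equiv), Bu4NBr (10 mol %), toluene, 80 °C
Reagents that add atoms: none
Why: Halide-catalysed nucleophilic ring opening of the terminal epoxide by the carboxylic acid (SN2 at the unsubstituted CH2) should give the 1,3-diacylglycerol with a free secondary hydroxyl; the glycerol stereocentre is carried over unchanged from 17 and the hindered acid reacts only through its carboxylate oxygen.

**Compound list**

1 | methyl acetoacetate | COC(=O)CC(C)=O | starting material
2 | (E)-hex-4-en-3-one | CCC(=O)/C=C/C | starting material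
3 | methyl (3S)-2-acetyl-3-methyl-5-oxoheptanoate (Michael adduct, C2 epimers) | COC(=O)C(C(C)=O)[C@@H](C)CC(=O)CC | intermediate
4 | methyl (6S)-2-hydroxy-2,3,6-trimethyl-4-oxocyclohexane-1-carboxylate (aldol, other centres undefined) | COC(=O)C1[C@@H](C)CC(=O)C(C)C1(C)O | intermediate
5 | methyl (1S,6S)-2,3,6-trimethyl-4-oxocyclohex-2-ene-1-carboxylate (cis isomer, equilibrates with the 1R epimer) | COC(=O)[C@H]1[C@@H](C)CC(=O)C(C)=C1C | intermediate
6 | 5-methylhex-4-enal | CC(C)=CCCC=O | starting material
7 | diethyl allylphosphonate | C=CCP(=O)(OCC)OCC | starting material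
8 | (3E)-8-methylnona-1,3,7-triene | C=C/C=C/CCC=C(C)C | intermediate
9 | methyl (1S,2S,4aR,8aR)-2,4a,8a-trimethyl-5-(4-methylpent-3-en-1-yl)-4-oxo-1,2,3,4,4a,5,8,8a-octahydronaphthalene-1-carboxylate (C5 epimers) | COC(=O)[C@H]1[C@@H](C)CC(=O)[C@]2(C)C(CCC=C(C)C)C=CC[C@]12C | intermediate
10 | methyl (1S,4aR,8aR)-2,4a,8a-trimethyl-5-(4-methylpent-3-en-1-yl)-4-oxo-1,4,4a,5,8,8a-hexahydronaphthalene-1-carboxylate | COC(=O)[C@H]1C(C)=CC(=O)[C@]2(C)C(CCC=C(C)C)C=CC[C@]12C | intermediate
11 | lithium enolate (C3=C4) of 12 | [Li+].COC(=O)[C@H]1[C@H](C)C=C([O-])[C@]2(C)C(CCC=C(C)C)C=CC[C@]12C | intermediate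
12 | methyl (1S,2R,4aR,8aR)-2,4a,8a-trimethyl-5-(4-methylpent-3-en-1-yl)-4-oxo-1,2,3,4,4a,5,8,8a-octahydronaphthalene-1-carboxylate (C5 epimers) | COC(=O)[C@H]1[C@H](C)CC(=O)[C@]2(C)C(CCC=C(C)C)C=CC[C@]12C | intermediate
13 | methyl (1S,2R,4aR,8aR)-2,4a,8a-trimethyl-5-(4-methylpent-3-en-1-yl)-4-oxo-1,2,3,4,4a,7,8,8a-octahydronaphthalene-1-carboxylate | COC(=O)[C@H]1[C@H](C)CC(=O)[C@]2(C)C(CCC=C(C)C)=CCC[C@]12C | intermediate
14 | hydrazone of 13 at C4 | COC(=O)[C@H]1[C@H](C)CC(=NN)[C@]2(C)C(CCC=C(C)C)=CCC[C@]12C | intermediate
15 | (1S,2R,4aR,8aR)-2,4a,8a-trimethyl-5-(4-methylpent-3-en-1-yl)-1,2,3,4,4a,7,8,8a-octahydronaphthalene-1-carboxylic acid | OC(=O)[C@H]1[C@H](C)CC[C@]2(C)C(CCC=C(C)C)=CCC[C@]12C | intermediate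
16 | (S)-glycidol, [(2S)-oxiran-2-yl]methanol | OC[C@H]1CO1 | starting material
17 | (R)-glycidyl acetate, [(2R)-oxiran-2-yl]methyl acetate | CC(=O)OC[C@H]1CO1 | intermediate
18 | (2S)-3-(acetyloxy)-2-hydroxypropyl (1S,2R,4aR,8aR)-2,4a,8a-trimethyl-5-(4-methylpent-3-en-1-yl)-1,2,3,4,4a,7,8,8a-octahydronaphthalene-1-carboxylate | CC(=O)OC[C@H](O)COC(=O)[C@H]1[C@H](C)CC[C@]2(C)C(CCC=C(C)C)=CCC[C@]12C | target

**Step count.** Total: 9 steps. Longest linear sequence: 7 steps (1, 3, 4, 5, 6, 7, 9).

**Steps most likely to fail**

Step 3. The cycloaddition may stall because the tetrasubstituted enone meets an unactivated 1-alkyl diene, the triene may oligomerise under the Lewis acid, and facial control may erode if the trans ester reacts competitively. The fallback sets out from 6 (with 5 as partner) and comes back at 9. Wittig olefination of 6 with Ph3P=CHC(O)CH3 should give (3E)-8-methylnona-3,7-dien-2-one F1. TBSOTf/Et3N should turn it into tert-butyl(dimethyl){[(3E)-8-methylnona-1,3,7-trien-2-yl]oxy}silane F2, a 2-silyloxy diene of the class for which the mixed aluminium Lewis acid is best established. Its cycloaddition to 5, in which the silyloxy and alkyl groups both direct the CH2 terminus to C8a, should give methyl (1S,2S,4aR,8aR)-7-[(tert-butyldimethylsilyl)oxy]-2,4a,8a-trimethyl-5-(4-methylpent-3-en-1-yl)-4-oxo-1,2,3,4,4a,5,8,8a-octahydronaphthalene-1-carboxylate F3. CsF/PhNTf2 should convert this into methyl (1S,2S,4aR,8aR)-2,4a,8a-trimethyl-5-(4-methylpent-3-en-1-yl)-4-oxo-7-{[(trifluoromethyl)sulfonyl]oxy}-1,2,3,4,4a,5,8,8a-octahydronaphthalene-1-carboxylate F4. Reduction with Pd(OAc)2/PPh3, Bu3N and HCO2H should then give 9.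

Step 6. The migration may stall at the hindered allylic methine C5–H, or the metal hydride may walk on toward the chain olefin. The fallback runs from 12 to 13 without a new isolated compound: a radical hydrogen-atom-transfer isomerisation (Co(salen)Cl with PhSiH3, benzene, 25 °C) replaces hydrometalation/β-hydride elimination. Reversible hydrogen-atom addition at C7 and abstraction of the C5 hydrogen should lead to the trisubstituted olefin, and there is no metal alkyl that can travel along the chain.

Step 5. The proton may enter C2 from the wrong face, the amide base may remove the γ-hydrogen at C1 and scramble that centre, and the ester may be partly reduced. The fallback runs from 10 to 12 without a new isolated compound: a ligand-controlled copper hydride conjugate reduction (Cu(OAc)2, the DTBM-SEGPHOS enantiomer that delivers hydride to the required face of C2, polymethylhydrosiloxane, t-BuOH, toluene) sets C2 under reagent control in a non-basic medium.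

Further compounds
F1 | step 3 | (3E)-8-methylnona-3,7-dien-2-one | CC(=O)/C=C/CCC=C(C)C
F2 | step 3 | tert-butyl(dimethyl){[(3E)-8-methylnona-1,3,7-trien-2-yl]oxy}silane | C=C(O[Si](C)(C)C(C)(C)C)/C=C/CCC=C(C)C
F3 | step 3 | methyl (1S,2S,4aR,8aR)-7-[(tert-butyldimethylsilyl)oxy]-2,4a,8a-trimethyl-5-(4-methylpent-3-en-1-yl)-4-oxo-1,2,3,4,4a,5,8,8a-octahydronaphthalene-1-carboxylate | COC(=O)[C@H]1[C@@H](C)CC(=O)[C@]2(C)C(CCC=C(C)C)C=C(O[Si](C)(C)C(C)(C)C)C[C@]12C
F4 | step 3 | methyl (1S,2S,4aR,8aR)-2,4a,8a-trimethyl-5-(4-methylpent-3-en-1-yl)-4-oxo-7-{[(trifluoromethyl)sulfonyl]oxy}-1,2,3,4,4a,5,8,8a-octahydronaphthalene-1-carboxylate | COC(=O)[C@H]1[C@@H](C)CC(=O)[C@]2(C)C(CCC=C(C)C)C=C(OS(=O)(=O)C(F)(F)F)C[C@]12C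
F0 | step 6 | none | none
F0 | step 5 | none | none
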